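Start from slowness: the question is how many times a flask's slowest feed fits into its run.

| flask | starting material | fresh partner | coupling partner | temperature | remark | time |
|---|---|---|---|---|---|---|
| ochre | 0.050 M | 0.090 M | 0.15 M | −15 °C | run made earlier |  |
| red | 0.20 M | 0.090 M | 0.15 M | 18 °C | run made earlier |  |
| midnight | 0.10 M | 0.0900 M | 0.150 M | 30 °C |  | 80 min |
| dusk | 0.10 M | 0.0900 M | 0.150 M | 0 °C |  | 80 min |
| spring | 0.10 M | 0.0900 M | 0.150 M | −30 °C |  | 80 min |

| run | time / min | target / % | starting material / % |
|---|---|---|---|
| ochre | 80.0 | 6 | 87 |
| ochre | 150 | 12 | 78 |
| ochre | 240 | 16 | 64 |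
| ochre | 300 | 21 | 63 |
| ochre | 360 | 20 | 60 |
| ochre | 480 | 27 | 54 |
| red | 8.00 | 6 | 66 |
| red | 10.0 | 8 | 61 |
| red | 20.0 | 8 | 51 |
| red | 40.0 | 7 | 46 |
| red | 50.0 | 8 | 48 |
| red | 90.0 | 7 | 45 |

(scatter of a reading: 2 percentage points)

- a species is counted by the starting material in it: one idle adduct counts as two
- amounts and yields of target count idle adduct too
- candidate steps: starting material + coupling partner -> open intermediate; coupling partner + fresh partner -> second intermediate; open intermediate + second intermediate <-> target; 2 second intermediate -> homo product; starting material + target <-> idle adduct; starting material -> decomposition product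
- in an amount of target, one idle adduct counts as one target

- which flask leads in amount of target, in percent of the starting material charged ("all alike" within 1.5 percentage points) (midnight / dusk / spring / all alike)
- how much target is there at the end, in percent of the starting material charged: midnight
- how much target is there at the end, in percent of the starting material charged: dusk
- how much target is there at the end, in percent of the starting material charged: spring

1. Ochre keeps 54% of its starting material at 480 min, a fall by the factor e in 779 min. Call this the feed time: the time in which coupling partner at its charge uses starting material, taken as pseudo-first-order. The same coupling partner charge stands in both runs and the three flasks.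

2. Red keeps 66% at 8.00 min, so its feed time is 19.3 min, shorter than ochre's by a factor of 40.5.

3. Ochre and red differ in starting material charge as well as in temperature, but I assume that the charge does not change the feed time. Taking the logarithm of the feed time as straight in temperature, I get 145 min for dusk, 5.01 min for midnight and 4190 min for spring. So 80 min holds 0.552 feed times in dusk, 16.0 in midnight and 0.0191 in spring. On that reckoning dusk uses 42.4% of its charge and spring 1.89%.

4. At the last readings, target per starting material used reads 58.7% in ochre and 12.7% in red. Spring, on ochre's share, gets 1.11%. Dusk, on the geometric mean of the two shares, gets 11.6%.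

5. That mean is the weak link. Red's target stands near 8% of its charge from 10.0 min on, which reads as a ceiling in amount rather than a share. On dusk's charge that amount is 16.0%, while ochre's share on dusk's conversion gives 24.9%. Dusk is colder than red, so I place it between them, at 20.0%. Midnight is warmer than red, and I put it below that ceiling, so my reckoning has dusk in the lead.

The forecast also names dusk, with 6% for midnight, 13% for dusk (lower than my figure) and 1.2% for spring: “The runs suggest a trade-off between slow feed at low temperature and poor capture of the intermediates when warm.”

The flasks give 2.73% in midnight, 18.6% in dusk and 0.0893% in spring, so dusk leads.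

    starting material + coupling partner → open intermediate (k = 0.00120 M⁻¹ s⁻¹, Ea = 72.0 kJ mol⁻¹)
    coupling partner + fresh partner → second intermediate (k = 0.00170 M⁻¹ s⁻¹, Ea = 56.0 kJ mol⁻¹)
    open intermediate + second intermediate ⇌ target (K = 95.0 M⁻¹, k = 0.0550 M⁻¹ s⁻¹, Ea = 38.0 kJ mol⁻¹, ΔH = −42.0 kJ mol⁻¹)
    2 second intermediate → homo product (k = 0.0220 M⁻¹ s⁻¹, Ea = 43.0 kJ mol⁻¹)
    starting material + target ⇌ idle adduct, settled at all times (K = 4.40 M⁻¹, ΔH = −42.0 kJ mol⁻¹)
    starting material → decomposition product (k = 5.90 × 10⁻⁷ s⁻¹, Ea = 92.0 kJ mol⁻¹)
    (constants at 0 °C)

Midnight shows what lies past the feed. At 20 min, which is 3.99 of my feed times, it holds 8.21% target. At 80 min it holds 2.73%, with coupling partner down to 0.336% of its charge. Without the falling back of target to open and second intermediate, midnight holds 54.4%. A midnight flask charged with 40.0% of that coupling partner reckons at 6.38 feed times, scaled by that charge, in its 80 min, and it ends at 0.653% target.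

The runs are simulated for an exercise, and the scatter is random.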